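The route dearomatises a flat chromone at its benzo ring. Everything rests on cutting the C5–O and C6–O bonds, which (after removal of HOCl from C7/C8) turns the target into a 2-(arylethyl)chromone. The key step exploits that C4a–C5–C6–C7–C8–C8a is a benzo ring whose C5 and C6 carry cis hydroxyls: a Rieske dioxygenase adds O2 across C5=C6 from one face, setting both stereocentres and leaving the C7=C8 alkene. Its precursor is the unprotected 2-[2-(3-hydroxy-4-methoxyphenyl)ethyl]chromone, reached in two steps. The C6 hydroxyl then directs a syn epoxidation of C7=C8, and chloride opens the epoxide at C8 with inversion.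

Key step: step 3

Assumption: the target SMILES is read as (5S,6S,7S,8R) in chromone numbering (O1, C2 … C8a), i.e. the hydroxyls at C5, C6 and C7 are mutually cis and the C8 chlorine is trans to them; the descriptors of all intermediates were re-derived from it.

Step 1
Reactants: 1 3-(3-hydroxy-4-methoxyphenyl)propanoic acid
Product: 2 methyl 3-(3-hydroxy-4-methoxyphenyl)propanoate
Conditions: MeOH, H2SO4 (cat.), reflux
Reagents that add atoms: methanol, CO
Why: Fischer esterification should convert only the carboxylic acid, since the phenol and the aryl methyl ether are inert to methanol and catalytic acid.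

Step 2
Reactants: 2 methyl 3-(3-hydroxy-4-methoxyphenyl)propanoate; 3 2'-hydroxyacetophenone
Product: 5 2-[2-(3-hydroxy-4-methoxyphenyl)ethyl]-4H-chromen-4-one, via β-diketone 4 (not isolated)
Conditions: LiHMDS (4.5 equiv), THF, −78 °C → rt; then AcOH, conc. HCl, 90 °C
Reagents that add atoms: none
Why: Claisen condensation of the acetophenone dianion with ester 2 (whose phenoxide is a spectator, so no protecting group is needed) should give the o-hydroxyaryl β-diketone 4, which cyclodehydrates under acid to the pyranone ring in the classical chromone synthesis; no stereocentre is formed.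

Step 3
Reactants: 5 2-[2-(3-hydroxy-4-methoxyphenyl)ethyl]-4H-chromen-4-one
Product: 6 (5S,6R)-5,6-dihydroxy-2-[2-(3-hydroxy-4-methoxyphenyl)ethyl]-5,6-dihydro-4H-chromen-4-one
Conditions: evolved Rieske dioxygenase (E. coli resting cells, with ferredoxin/reductase and formate dehydrogenase), air, HCO2Na, KPi pH 7.2, 5% DMSO, 30 °C
Reagents that add atoms: dioxygen, O=O
Why: Proposed new method: electrons from NADH reach the Rieske [2Fe–2S] cluster and the mononuclear non-heme iron, which binds O2 side-on and transfers both oxygen atoms to the same face of the C5=C6 bond of the benzo ring, so C5–O and C6–O form suprafacially (cis by mechanism) and C7=C8 stays behind as an alkene conjugated to the pyranone. The closest known reaction type is the cis-dihydroxylation of naphthalene, quinolines and other benzo-fused heteroarenes on their carbocyclic ring by naphthalene, toluene and biphenyl dioxygenases; a chromone has not been shown as substrate, hence the label. No ring is closed in this step. Both new stereocentres, C5 (S) and C6 (R), are set by the enzyme, namely by which enantiotopic face of the benzo ring the pocket presents to iron; wild-type naphthalene dioxygenase gives the (1R,2S)-diol from naphthalene, which would correspond to the opposite sense if the chromone bound alike, so face selection is a criterion of the screening and evolution campaign. The step needs regioselectivity for C5–C6 over C7–C8 and over the aryl ring: the substrate contributes the C4=O peri to C5 as a polar anchor, an electron-poor non-benzenoid pyranone ring and a 1,2,4-trisubstituted guaiacyl ring that is a poor dioxygenase substrate, while the remaining control has to come from the engineered pocket. The cis-diol is the target minus HOCl across C7=C8, so no stereocentre has to be corrected afterwards.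

Step 4
Reactants: 6 (5S,6R)-5,6-dihydroxy-2-[2-(3-hydroxy-4-methoxyphenyl)ethyl]-5,6-dihydro-4H-chromen-4-one
Product: 7 (5S,6S,7S,8S)-7,8-epoxy-5,6-dihydroxy-2-[2-(3-hydroxy-4-methoxyphenyl)ethyl]-5,6,7,8-tetrahydro-4H-chromen-4-one (oxirane oxygen cis to both hydroxyls)
Conditions: VO(acac)2 (5 mol %), t-BuOOH (1.3 equiv), CH2Cl2, 0 °C → rt
Reagents that add atoms: tert-butyl hydroperoxide, CC(C)(C)OO
Why: In this vanadium-catalysed hydroxyl-directed epoxidation of an allylic alcohol, the C6 alkoxide on vanadium should deliver the peroxide oxygen to the face of C7=C8 on which it sits, which sets C7 and C8 with the oxirane cis to the C6 (and C5) hydroxyl, while the pyranone C2=C3 bond and the aryl ring carry no directing hydroxyl and should stay untouched.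

Step 5
Reactants: 7 (5S,6S,7S,8S)-7,8-epoxy-5,6-dihydroxy-2-[2-(3-hydroxy-4-methoxyphenyl)ethyl]-5,6,7,8-tetrahydro-4H-chromen-4-one
Product: 8 (5S,6S,7S,8R)-8-chloro-5,6,7-trihydroxy-2-[2-(3-hydroxy-4-methoxyphenyl)ethyl]-5,6,7,8-tetrahydro-4H-chromen-4-one
Conditions: HCl (4 M in dioxane, 1.5 equiv), THF, −20 → 0 °C
Reagents that add atoms: hydrogen chloride, Cl
Why: In this acid-promoted SN2-type opening of a 2,3-epoxy alcohol, chloride should attack C8, which is allylic to the C8a=C4a bond and remote from the deactivating C6 oxygen, from the face opposite the oxirane oxygen, so C8 is inverted (Cl trans to the C7 hydroxyl) and C5, C6 and C7 keep their configuration.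

Compound list
1 | 3-(3-hydroxy-4-methoxyphenyl)propanoic acid | COc1ccc(CCC(=O)O)cc1O | starting material
2 | methyl 3-(3-hydroxy-4-methoxyphenyl)propanoate | COC(=O)CCc1ccc(OC)c(O)c1 | intermediate
3 | 2'-hydroxyacetophenone | CC(=O)c1ccccc1O | starting material
4 | 1-(2-hydroxyphenyl)-5-(3-hydroxy-4-methoxyphenyl)pentane-1,3-dione (β-diketone, not isolated) | COc1ccc(CCC(=O)CC(=O)c2ccccc2O)cc1O | intermediate
5 | 2-[2-(3-hydroxy-4-methoxyphenyl)ethyl]-4H-chromen-4-one | COc1ccc(CCc2cc(=O)c3ccccc3o2)cc1O | intermediate
6 | (5S,6R)-5,6-dihydroxy-2-[2-(3-hydroxy-4-methoxyphenyl)ethyl]-5,6-dihydro-4H-chromen-4-one | COc1ccc(CCc2cc(=O)c3c(o2)C=C[C@@H](O)[C@H]3O)cc1O | intermediate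
7 | (5S,6S,7S,8S)-7,8-epoxy-5,6-dihydroxy-2-[2-(3-hydroxy-4-methoxyphenyl)ethyl]-5,6,7,8-tetrahydro-4H-chromen-4-one | COc1ccc(CCc2cc(=O)c3c(o2)[C@H]4O[C@H]4[C@@H](O)[C@H]3O)cc1O | intermediate
8 | (5S,6S,7S,8R)-8-chloro-5,6,7-trihydroxy-2-[2-(3-hydroxy-4-methoxyphenyl)ethyl]-5,6,7,8-tetrahydro-4H-chromen-4-one (CNP0362174.1) | COc1ccc(CCc2cc(=O)c3c(o2)[C@H](Cl)[C@@H](O)[C@@H](O)[C@H]3O)cc1O | target

Total step count: 5. Longest linear sequence: 5 steps (1 → 2 → 5 → 6 → 7 → 8).

Steps most likely to fail

Step 3. What may go wrong: no productive binding of the large chromone, oxygenation at C7–C8 or on the guaiacyl ring instead of C5–C6, delivery to the wrong enantiotopic face, or dehydration of the diene diol to a phenol in the broth. The fallback uses known chemistry only, sets out from ester 2 and returns at 6; it builds the carbocycle saturated and unveils its unsaturation last.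
- Ester 2 is condensed with the polyanion of commercial 2-acetylcyclohexane-1,3-dione (LDA, THF; Hauser-type Claisen at the acetyl methyl) to the tetraketone F1.
- Acid cyclodehydration of F1 gives 2-[2-(3-hydroxy-4-methoxyphenyl)ethyl]-7,8-dihydro-4H-chromene-4,5(6H)-dione F2.
- Kinetic enolisation of the C5 ketone (LDA, −78 °C) and PhSeCl give the 6-phenylselanyl ketone F3, and Luche reduction gives the hydroxy selenide F4.
- H2O2 converts F4 into the selenoxide F5, whose syn-elimination away from the carbinol gives the racemic allylic alcohol 5-hydroxy-5,8-dihydrochromone F6 (C6=C7), to be handled cold and neutral.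
- VO(acac)2/t-BuOOH epoxidises C6=C7 cis to the C5 hydroxyl to give the racemic epoxy alcohol F7.
- Lipase-catalysed acylation with vinyl acetate resolves F7, and the (5S)-acetate F8 is carried on.
- K2CO3 in methanol removes the acetate and deprotonates C8 (vinylogous to C4=O); E1cB opening of the C7–O bond gives the cis-5,6-diol with the C7=C8 bond, which is 6.

Step 4. What may go wrong: chelation of vanadium by the cis-diol and the phenol stalls turnover, the guaiacyl phenol is oxidised, or Lewis-acid-assisted dehydration re-aromatises the diene diol. The fallback sets out from 6 and returns at 7 without a new compound: Henbest epoxidation with buffered mCPBA (NaHCO3, CH2Cl2/EtOAc, 0 °C). It replaces the catalytic metal-alkoxide template by a stoichiometric peracid whose hydrogen bond to the allylic C6 hydroxyl carries the oxygen to the same face.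

Step 5. What may go wrong: competing attack at C7, partial ionisation at C8 with loss of clean inversion, or acid-induced dehydration of the polyol. The fallback sets out from 7 and returns at 8 without a new compound: proton-free, chelation-controlled opening of the 2,3-epoxy alcohol unit (C6–OH with the C7–C8 oxirane) with Ti(OiPr)4 and a chloride salt (Et2NH·HCl) in CH2Cl2. Titanium bridges the C6 alkoxide and the oxirane oxygen and directs chloride to the distal carbon C8 with inversion.

Further compounds
F1 | step 3 | 2-[5-(3-hydroxy-4-methoxyphenyl)-3-oxopentanoyl]cyclohexane-1,3-dione (tetraketone, not isolated) | COc1ccc(CCC(=O)CC(=O)C2C(=O)CCCC2=O)cc1O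
F2 | step 3 | 2-[2-(3-hydroxy-4-methoxyphenyl)ethyl]-7,8-dihydro-4H-chromene-4,5(6H)-dione | COc1ccc(CCc2cc(=O)c3c(o2)CCCC3=O)cc1O
F3 | step 3 | rac-2-[2-(3-hydroxy-4-methoxyphenyl)ethyl]-6-(phenylselanyl)-7,8-dihydro-4H-chromene-4,5(6H)-dione | COc1ccc(CCc2cc(=O)c3c(o2)CCC([Se]c4ccccc4)C3=O)cc1O
F4 | step 3 | 5-hydroxy-2-[2-(3-hydroxy-4-methoxyphenyl)ethyl]-6-(phenylselanyl)-5,6,7,8-tetrahydro-4H-chromen-4-one (racemic, mixture of diastereomers) | COc1ccc(CCc2cc(=O)c3c(o2)CCC([Se]c4ccccc4)C3O)cc1O
F5 | step 3 | selenoxide of F4 (not isolated) | COc1ccc(CCc2cc(=O)c3c(o2)CCC([Se](=O)c4ccccc4)C3O)cc1O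
F6 | step 3 | rac-5-hydroxy-2-[2-(3-hydroxy-4-methoxyphenyl)ethyl]-5,8-dihydro-4H-chromen-4-one | COc1ccc(CCc2cc(=O)c3c(o2)CC=CC3O)cc1O
F7 | step 3 | rac-(5S,6S,7R)-6,7-epoxy-5-hydroxy-2-[2-(3-hydroxy-4-methoxyphenyl)ethyl]-5,6,7,8-tetrahydro-4H-chromen-4-one (oxirane cis to the hydroxyl; one enantiomer drawn) | COc1ccc(CCc2cc(=O)c3c(o2)C[C@H]4O[C@H]4[C@H]3O)cc1O
F8 | step 3 | (5S,6R,7R)-5-acetoxy-6,7-epoxy-2-[2-(3-hydroxy-4-methoxyphenyl)ethyl]-5,6,7,8-tetrahydro-4H-chromen-4-one | COc1ccc(CCc2cc(=O)c3c(o2)C[C@H]4O[C@H]4[C@H]3OC(C)=O)cc1O
F0 | step 4 | none | none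
F0 | step 5 | none | none
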